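**Retrosynthetic overview**
1. The target comes from saturation of a vinyl group. The vinyl ketone comes from an enantioselective rhodium-catalysed hydroacylation of buta-1,3-diene by the fully assembled aldehyde, which forms the bond from the carbonyl carbon to the stereogenic α carbon.
2. Feature used: the ketone carbon sits on C5′ of ring A (benzene: C1′ CH2, C2′ OCH3, C4′ and C6′ OH), between two hydroxyls. It is therefore the formyl carbon of a 2,6-dihydroxybenzaldehyde that can chelate rhodium, and the only stereocenter (the α carbon with its CH3 and C2H5) is butadiene plus one hydrogen.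
3. The assembled aldehyde comes from the C3(ring B)–CH2–C1′(ring A) bridge: hydroxypyranone, Eschenmoser's salt (Mannich base, then methylidene dione) and 2,6-dihydroxy-4-methoxybenzaldehyde.
4. The hydroxypyranone comes from the silyl enol ether of pentan-3-one and malonyl dichloride; the benzaldehyde comes from para-O-methylation of 2,4,6-trihydroxybenzaldehyde.
5. Rings: ring A is bought; ring B (the 2-pyranone) is the only ring built (step 3); nothing closes after that.

Key step: step 5

Assumption: the hand of the bisphosphine that leads to the 2R ketone cannot be deduced beforehand; the ligand in step 5 is whichever antipode a test run, checked against material from the fallback to step 5, shows to give 2R.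

**Step 1**
Reactants: 1 2,4,6-trihydroxybenzaldehyde
Product: 2 2,6-dihydroxy-4-methoxybenzaldehyde
Conditions: Me2SO4 (1.0 equiv), K2CO3 (1.0 equiv), acetone, rt
Reagents that add atoms: dimethyl sulfate, COS(=O)(=O)OC
Why: Williamson etherification; the para hydroxyl is the only one not held in a hydrogen bond to the formyl oxygen and gives the most reactive phenoxide, so one equivalent of base and alkylating agent should methylate it first.

**Step 2**
Reactants: 3 pentan-3-one
Product: 4 (Z)-3-(trimethylsilyloxy)pent-2-ene (major isomer; either geometry serves)
Conditions: TMSOTf (1.1 equiv), Et3N (1.3 equiv), Et2O, 0 °C to rt; distil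
Reagents that add atoms: trimethylsilyl trifluoromethanesulfonate, C[Si](C)(C)OS(=O)(=O)C(F)(F)F
Why: Silyl enol ether formation by soft enolisation; the ketone is symmetrical, so there is no regiochemical question and the alkene geometry is lost in the next step.

**Step 3**
Reactants: 4 (Z)-3-(trimethylsilyloxy)pent-2-ene; 5 malonyl dichloride
Product: 7 6-ethyl-4-hydroxy-5-methyl-2H-pyran-2-one, via diketo acid chloride 6 (not isolated)
Conditions: Et2O, −78 °C to rt; filter the precipitate
Reagents that add atoms: none
Why: Effenberger-type pyranone synthesis; C-acylation of the silyl enol ether by one acid chloride gives 6, whose enol oxygen closes the six-membered lactone on the second acid chloride (O-acylation), and tautomerisation gives the 4-hydroxy-2-pyranone of ring B.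

**Step 4**
Reactants: 7 6-ethyl-4-hydroxy-5-methyl-2H-pyran-2-one; 2 2,6-dihydroxy-4-methoxybenzaldehyde
Product: 10 3-[(6-ethyl-4-hydroxy-5-methyl-2-oxo-2H-pyran-3-yl)methyl]-2,6-dihydroxy-4-methoxybenzaldehyde, via Mannich base 8 (not isolated), via methylidene dione 9 (not isolated)
Conditions: 7, CH2=NMe2+ I− (1.0 equiv), MeCN, rt; then 2 (2 equiv), 50 °C
Reagents that add atoms: N,N-dimethylmethylideneammonium iodide (Eschenmoser's salt), C[N+](C)=C.[I-]
Why: Mannich reaction followed by elimination and Friedel–Crafts-type conjugate addition; C3 of the pyranone is aminomethylated, 8 loses dimethylamine on warming to give 9, and one of the two equivalent free ring carbons of 2 adds to it, while pre-forming 8 and using 2 in excess should hold back the bis(pyranonyl)methane and double benzylation of the arene.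

**Step 5**
Reactants: 10 3-[(6-ethyl-4-hydroxy-5-methyl-2-oxo-2H-pyran-3-yl)methyl]-2,6-dihydroxy-4-methoxybenzaldehyde; 11 buta-1,3-diene
Product: 12 3-{[2,4-dihydroxy-6-methoxy-3-[(2R)-2-methylbut-3-enoyl]phenyl]methyl}-6-ethyl-4-hydroxy-5-methyl-2H-pyran-2-one
Conditions: [Rh(C8H12)2]BF4 (5 mol %; C8H12 = cycloocta-1,5-diene), DTBM-SEGPHOS (5.5 mol %), NaOAc (10 mol %), 11 (5 equiv), ClCH2CH2Cl, 40 °C, sealed tube; vent, short silica plug, use at once
Reagents that add atoms: none
Why: Proposed new method: a flanking hydroxyl of 10 binds monovalent rhodium as the phenoxide (acetate takes up the HBF4) and delivers the formyl C–H for oxidative addition, giving a five-membered acyl hydride chelate of trivalent rhodium that resists decarbonylation; 11 inserts into Rh–H to give a 1-methylallyl (crotyl) complex, and C–C reductive elimination at the methyl-bearing allyl terminus releases 12 and returns monovalent rhodium. The closest known reaction types are rhodium- and cobalt-catalysed hydroacylations of 1,3-dienes and other alkenes by salicylaldehydes and the RuHCl(CO)(PPh3)3-catalysed aldehyde–diene coupling to α-methyl β,γ-unsaturated ketones; an enantioselective branched addition to butadiene itself by a 2,6-dihydroxybenzaldehyde that carries a free hydroxypyranone has not been shown. No ring closes. The new stereocenter is under catalyst control: the C2-symmetric bisphosphine decides which face of the substituted allyl terminus meets the acyl carbon, and the antipode giving 2R is used. The step needs branched (1,2) against linear (1,4) coupling, which the substrate's phenoxide chelate should secure by keeping the acyl ligand cis to the allyl group in a saturated complex where the more substituted, more weakly bound terminus couples, helped by the bulky aryl groups of the phosphine. It also needs the double bond to stay out of conjugation, for which the acetate-buffered, base-free medium, excess 11 and immediate use of crude 12 are chosen.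

**Step 6**
Reactants: 12 3-{[2,4-dihydroxy-6-methoxy-3-[(2R)-2-methylbut-3-enoyl]phenyl]methyl}-6-ethyl-4-hydroxy-5-methyl-2H-pyran-2-one
Product: 13 3-{[2,4-dihydroxy-6-methoxy-3-[(2R)-2-methylbutanoyl]phenyl]methyl}-6-ethyl-4-hydroxy-5-methyl-2H-pyran-2-one
Conditions: H2 (1 atm), RhCl(PPh3)3 (5 mol %), toluene–EtOH (1:1), rt
Reagents that add atoms: none
Why: Homogeneous hydrogenation with Wilkinson's catalyst; the unhindered monosubstituted alkene should be reduced far faster than the substituted, electron-poor pyranone double bonds or the ketone, under neutral conditions, so the α stereocenter from step 5 is carried over unchanged (the descriptor stays R because ethyl takes the rank of vinyl).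

**Compound list**
1 | 2,4,6-trihydroxybenzaldehyde | O=Cc1c(O)cc(O)cc1O | starting material
2 | 2,6-dihydroxy-4-methoxybenzaldehyde | COc1cc(O)c(C=O)c(O)c1 | intermediate
3 | pentan-3-one | CCC(=O)CC | starting material
4 | (Z)-3-(trimethylsilyloxy)pent-2-ene | C/C=C(\O[Si](C)(C)C)CC | intermediate
5 | malonyl dichloride (propanedioyl dichloride) | O=C(Cl)CC(=O)Cl | starting material
6 | 4-methyl-3,5-dioxoheptanoyl chloride (racemic at C4, centre lost on enolisation; formed in the flask) | CCC(=O)C(C)C(=O)CC(=O)Cl | intermediate
7 | 6-ethyl-4-hydroxy-5-methyl-2H-pyran-2-one | CCc1oc(=O)cc(O)c1C | intermediate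
8 | 3-[(dimethylamino)methyl]-6-ethyl-4-hydroxy-5-methyl-2H-pyran-2-one (Mannich base, present as its hydroiodide; formed in the flask) | CCc1oc(=O)c(CN(C)C)c(O)c1C | intermediate
9 | 6-ethyl-5-methyl-3-methylidene-2H-pyran-2,4(3H)-dione (formed in the flask) | CCC1=C(C)C(=O)C(=C)C(=O)O1 | intermediate
10 | 3-[(6-ethyl-4-hydroxy-5-methyl-2-oxo-2H-pyran-3-yl)methyl]-2,6-dihydroxy-4-methoxybenzaldehyde | CCc1oc(=O)c(Cc2c(OC)cc(O)c(C=O)c2O)c(O)c1C | intermediate
11 | buta-1,3-diene | C=CC=C | starting material
12 | 3-{[2,4-dihydroxy-6-methoxy-3-[(2R)-2-methylbut-3-enoyl]phenyl]methyl}-6-ethyl-4-hydroxy-5-methyl-2H-pyran-2-one | CCc1oc(=O)c(Cc2c(OC)cc(O)c(C(=O)[C@H](C)C=C)c2O)c(O)c1C | intermediate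
13 | 3-{[2,4-dihydroxy-6-methoxy-3-[(2R)-2-methylbutanoyl]phenyl]methyl}-6-ethyl-4-hydroxy-5-methyl-2H-pyran-2-one | CCc1oc(=O)c(Cc2c(OC)cc(O)c(C(=O)[C@H](C)CC)c2O)c(O)c1C | target

**Step count**
Total: 6 steps. Longest linear sequence: 5 steps (3 → 4 → 7 → 10 → 12 → 13; steps 2 to 6).

**Steps most likely to fail**

Step 5 (carries the label). What may go wrong:
- coupling at the unsubstituted allyl terminus, giving the linear 1,4-adduct;
- poor facial selectivity;
- migration of the double bond into conjugation with loss of the α configuration;
- slow turnover because the polyphenolic substrate and product hold the rhodium.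

Fallback by known chemistry, setting out from pyranone 7 and coming back at target 13, with the stereocenter bought in. Commercially available 5-methoxybenzene-1,3-diol is protected (MOMCl, i-Pr2NEt, CH2Cl2) as 1-methoxy-3,5-bis(methoxymethoxy)benzene F1. Commercially available (2R)-2-methylbutanoic acid is converted (MeNHOMe·HCl, EDC·HCl, i-Pr2NEt, CH2Cl2) into (2R)-N-methoxy-N,2-dimethylbutanamide F2. F1 is lithiated between the two MOM ethers (n-butyllithium, THF, 0 °C; directed ortho-metalation) to [4-methoxy-2,6-bis(methoxymethoxy)phenyl]lithium F3. F3 is acylated by F2 at −78 °C (Weinreb ketone synthesis; the chelated tetrahedral adduct shields the α centre) to (2R)-1-[4-methoxy-2,6-bis(methoxymethoxy)phenyl]-2-methylbutan-1-one F4. HCl in MeOH at rt removes both MOM groups to give (2R)-1-(2,6-dihydroxy-4-methoxyphenyl)-2-methylbutan-1-one F5. F5 (slight excess) is then benzylated at one of its two equivalent free ring carbons by Mannich base 8, made from 7 and Eschenmoser's salt as in step 4 (through 9), to give 13 directly. The same material would serve as the reference for assigning the configuration of the hydroacylation product.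

Step 4. What may go wrong:
- a second benzylation of the arene;
- return of the Mannich base to free pyranone, followed by self-coupling to the bis(pyranonyl)methane;
- slow addition of the formyl-deactivated arene;
- condensation of the formyl group with any free pyranone.

Fallback with the roles reversed, setting out from 2 and coming back at 10. 2 is aminomethylated once (Eschenmoser's salt, 1.0 equiv, CH2Cl2, rt; phenol Mannich reaction) to 3-[(dimethylamino)methyl]-2,6-dihydroxy-4-methoxybenzaldehyde F6, which is isolated and heated with pyranone 7 in 1,4-dioxane at 90 °C. Loss of dimethylamine gives the ortho-quinone methide 2-hydroxy-4-methoxy-5-methylidene-6-oxocyclohexa-1,3-diene-1-carbaldehyde F7, which C3 of 7 traps by conjugate addition to give 10. One CH2 per arene is then fixed by construction and the pyranone cannot couple with itself.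

Step 1. What may go wrong: alkylation running on to the 4,6-dimethyl ether, leaving a mixture that is hard to separate.

Fallback setting out from 1 and coming back at 2. 1 is methylated exhaustively (Me2SO4 in excess, K2CO3, acetone, reflux) to 2,4,6-trimethoxybenzaldehyde F8 (also an article of commerce). The two methyl ethers ortho to the formyl group are then cleaved with AlCl3 (excess, chlorobenzene, 60 °C; carbonyl-chelation-directed demethylation), and the para ether, which cannot chelate, should remain.

**Further compounds**
F1 | step 5 | 1-methoxy-3,5-bis(methoxymethoxy)benzene | COCOc1cc(OC)cc(OCOC)c1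
F2 | step 5 | (2R)-N-methoxy-N,2-dimethylbutanamide | CC[C@@H](C)C(=O)N(C)OC
F3 | step 5 | [4-methoxy-2,6-bis(methoxymethoxy)phenyl]lithium | [Li]c1c(OCOC)cc(OC)cc1OCOC
F4 | step 5 | (2R)-1-[4-methoxy-2,6-bis(methoxymethoxy)phenyl]-2-methylbutan-1-one | CC[C@@H](C)C(=O)c1c(OCOC)cc(OC)cc1OCOC
F5 | step 5 | (2R)-1-(2,6-dihydroxy-4-methoxyphenyl)-2-methylbutan-1-one | CC[C@@H](C)C(=O)c1c(O)cc(OC)cc1O
F6 | step 4 | 3-[(dimethylamino)methyl]-2,6-dihydroxy-4-methoxybenzaldehyde | CN(C)Cc1c(OC)cc(O)c(C=O)c1O
F7 | step 4 | 2-hydroxy-4-methoxy-5-methylidene-6-oxocyclohexa-1,3-diene-1-carbaldehyde | C=C1C(=O)C(C=O)=C(O)C=C1OC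
F8 | step 1 | 2,4,6-trimethoxybenzaldehyde | COc1cc(OC)c(C=O)c(OC)c1
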